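The route rests on cutting the dioxane at C2–C3 and at the O–C bond of the CH2OH carbon. C2, C3 and the CH2OH carbon are each singly oxygenated and the oxygen on C3 (O4) already belongs to ring A, so this three-carbon unit is an oxetane in disguise. One Paternò–Büchi photocycloaddition of ring B aldehyde 2 with ring A aryl vinyl ether 9 makes both bonds, the four-membered ring and both stereocentres. Phenol O1 later opens the oxetane at benzylic C2 with inversion, which gives the cis dioxane and frees CH2OH. In 9, O1 is a triisopropylsilyl ether (stable to the base that makes the vinyl ether) and bromine marks C7.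

Key step: step 6

Assumption: dioxane locants are O1, C2 (aryl), C3 (CH2OH), O4, C5 (OMe), C7 (side chain) and oxetane locants are O1, C2 (aryl), C3 (aryloxy), C4 (CH2); boronate 14 is taken as purchasable (otherwise one hydroboration of propargyl alcohol with pinacolborane).

Step 1
Reactants: 1 3,4-dihydroxy-5-methoxybenzaldehyde
Product: 2 3,4-diacetoxy-5-methoxybenzaldehyde
Conditions: Ac2O, pyridine, DMAP (cat.), CH2Cl2, 0 °C to rt
Reagents that add atoms: acetic anhydride, CC(=O)OC(C)=O
Why: DMAP-catalysed O-acylation should esterify both phenols and leave the aldehyde untouched.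

Step 2
Reactants: 3 5-bromo-2-hydroxy-3-methoxybenzaldehyde; 4 1-bromo-2-chloroethane (excess)
Product: 5 5-bromo-2-(2-chloroethoxy)-3-methoxybenzaldehyde
Conditions: K2CO3, DMF, 60 °C
Reagents that add atoms: none
Why: Williamson ether synthesis in which the phenoxide should displace bromide, the better leaving group, so that the chloride stays as the masked vinyl group.

Step 3
Reactants: 5 5-bromo-2-(2-chloroethoxy)-3-methoxybenzaldehyde
Product: 7 5-bromo-2-(2-chloroethoxy)-3-methoxyphenol, via aryl formate 6 (not isolated)
Conditions: mCPBA, CH2Cl2, rt; then HCl (cat.), MeOH, rt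
Reagents that add atoms: mCPBA (3-chloroperoxybenzoic acid), OOC(=O)c1cccc(Cl)c1
Why: Baeyer–Villiger (Dakin-type) oxidation in which the ortho-alkoxy aryl group should migrate in the Criegee intermediate, and acidic methanolysis of the formate avoids a phenoxide that could close onto the chloroethyl chain.

Step 4
Reactants: 7 5-bromo-2-(2-chloroethoxy)-3-methoxyphenol
Product: 8 [5-bromo-2-(2-chloroethoxy)-3-methoxyphenoxy]triisopropylsilane
Conditions: TIPSCl, imidazole, DMF, rt
Reagents that add atoms: triisopropylsilyl chloride, CC(C)[Si](Cl)(C(C)C)C(C)C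
Why: imidazole-promoted silylation of the phenol, with the bulky triisopropylsilyl group chosen because it should resist alkoxide attack at silicon in step 5.

Step 5
Reactants: 8 [5-bromo-2-(2-chloroethoxy)-3-methoxyphenoxy]triisopropylsilane
Product: 9 [5-bromo-2-(ethenyloxy)-3-methoxyphenoxy]triisopropylsilane
Conditions: KOtBu, THF/DMSO, 0 °C to rt
Reagents that add atoms: none
Why: E2 dehydrochlorination of a 2-chloroethyl aryl ether, the standard route to aryl vinyl ethers, which the hindered silyl ether and the aryl bromide should survive at or below room temperature.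

Step 6
Reactants: 2 3,4-diacetoxy-5-methoxybenzaldehyde; 9 [5-bromo-2-(ethenyloxy)-3-methoxyphenoxy]triisopropylsilane
Product: 11 (2R,3R)-2-(3,4-diacetoxy-5-methoxyphenyl)-3-[4-bromo-2-methoxy-6-(triisopropylsilyloxy)phenoxy]oxetane (cis), via triplet 1,4-biradical 10 (not isolated)
Conditions: hν (350 nm), TADDOL (3 equiv, one enantiomer, chosen so that 11 is formed), toluene, −78 °C
Reagents that add atoms: none
Why: Proposed new method: excitation of 2 gives its n,π* triplet, whose oxygen bonds to the CH2 terminus of the electron-rich vinyl ether 9, and the triplet 1,4-biradical 10 (benzylic radical at C2, α-aryloxy radical at C3) closes the C2–C3 bond after intersystem crossing, so the oxetane is closed stepwise, O–C4 first and C2–C3 second (Paternò–Büchi [2+2]). The closest known reaction types are the racemic triplet Paternò–Büchi reaction of aromatic aldehydes with enol ethers to 3-alkoxyoxetanes, its hydroxy-directed variant in which an O–H···O=C hydrogen bond steers the addition, and the hydrogen-bond activation of aldehydes by TADDOL in ground-state cycloadditions; an enantioselective version with a plain aryl aldehyde and an aryl vinyl ether has not been shown. The diol trans-2,2-dimethyl-α,α,α′,α′-tetraphenyl-1,3-dioxolane-4,5-dimethanol, in excess at low temperature, is expected to stay hydrogen-bonded to the aldehyde oxygen through C–O bond formation and biradical closure and to screen one face of the benzylic radical, which sets C2; its phenyl groups lie above the aldehyde triplet in energy and should not quench it. C3 is set relative to C2 by the biradical conformation with near-orthogonal radical orbitals that permits spin inversion and should lead to the cis oxetane. The step needs regioselectivity for the 3-aryloxy isomer (secured by the unhindered, nucleophilic CH2 terminus and the radical-stabilising aryloxy oxygen), cis diastereoselectivity and enantioselectivity (host); the acetoxy groups keep the lowest triplet of 2 n,π* in character, the silyl ether removes the phenolic O–H that would quench it, and bromine instead of the alkene at C7 leaves no second triplet acceptor.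

Step 7
Reactants: 11 (2R,3R)-cis-oxetane silyl ether
Product: 12 (2R,3R)-2-(3,4-diacetoxy-5-methoxyphenyl)-3-(4-bromo-2-hydroxy-6-methoxyphenoxy)oxetane (cis)
Conditions: Bu4NF, AcOH (1:1), THF, 0 °C
Reagents that add atoms: none
Why: fluoride-induced cleavage of the aryl silyl ether, buffered with acetic acid so that the aryl acetates and the oxetane should remain intact and no stereocentre is touched.

Step 8
Reactants: 12 (2R,3R)-cis-oxetane phenol
Product: 13 5-[(2S,3R)-7-bromo-3-(hydroxymethyl)-5-methoxy-2,3-dihydro-1,4-benzodioxin-2-yl]-3-methoxy-1,2-phenylene diacetate (cis)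
Conditions: (PhO)2P(O)OH (10 mol%), toluene, rt
Reagents that add atoms: none
Why: acid-catalysed intramolecular oxetane opening (6-exo-tet etherification, as in the phosphoric-acid-catalysed opening of 3-aryloxyoxetanes by a neighbouring phenol) in which O1 should attack benzylic C2 opposite the leaving oxygen, so that C2 is inverted to S while C3 stays R and the substituents end up cis, the acetoxy groups suppressing a free benzylic cation while the remaining cationic character still favours C2 over C4.

Step 9
Reactants: 13 cis-dioxane bromide; 14 (E)-3-(4,4,5,5-tetramethyl-1,3,2-dioxaborolan-2-yl)prop-2-en-1-ol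
Product: 15 5-[(2S,3R)-3-(hydroxymethyl)-7-[(E)-3-hydroxyprop-1-enyl]-5-methoxy-2,3-dihydro-1,4-benzodioxin-2-yl]-3-methoxy-1,2-phenylene diacetate
Conditions: Pd(dppf)Cl2 (5 mol%), CsF, dioxane, 80 °C
Reagents that add atoms: none
Why: Suzuki–Miyaura coupling (oxidative addition of zerovalent palladium into the C7–Br bond, fluoride-promoted transmetalation with retention of the E geometry) under non-aqueous fluoride conditions that should largely spare the acetates, whose partial loss would not matter because step 10 removes them.

Step 10
Reactants: 15 diacetate of the target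
Product: 16 5-[(2S,3R)-3-(hydroxymethyl)-7-[(E)-3-hydroxyprop-1-enyl]-5-methoxy-2,3-dihydro-1,4-benzodioxin-2-yl]-3-methoxybenzene-1,2-diol (CNP0174261.1)
Conditions: K2CO3 (cat.), MeOH, N2, 0 °C
Reagents that add atoms: none
Why: base-catalysed transesterification (Zemplén-type methanolysis) of the two aryl acetates, cold and oxygen-free so that the catechol, the E-allylic alcohol and the cis C2/C3 centres should be unaffected.

Compound list
1 | 3,4-dihydroxy-5-methoxybenzaldehyde (5-hydroxyvanillin) | COc1cc(C=O)cc(O)c1O | starting material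
2 | 3,4-diacetoxy-5-methoxybenzaldehyde (ring B aldehyde) | COc1cc(C=O)cc(OC(C)=O)c1OC(C)=O | intermediate
3 | 5-bromo-2-hydroxy-3-methoxybenzaldehyde (5-bromo-o-vanillin) | COc1cc(Br)cc(C=O)c1O | starting material
4 | 1-bromo-2-chloroethane | ClCCBr | starting material
5 | 5-bromo-2-(2-chloroethoxy)-3-methoxybenzaldehyde | COc1cc(Br)cc(C=O)c1OCCCl | intermediate
6 | 5-bromo-2-(2-chloroethoxy)-3-methoxyphenyl formate (not isolated) | COc1cc(Br)cc(OC=O)c1OCCCl | intermediate
7 | 5-bromo-2-(2-chloroethoxy)-3-methoxyphenol | COc1cc(Br)cc(O)c1OCCCl | intermediate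
8 | [5-bromo-2-(2-chloroethoxy)-3-methoxyphenoxy]triisopropylsilane | COc1cc(Br)cc(O[Si](C(C)C)(C(C)C)C(C)C)c1OCCCl | intermediate
9 | [5-bromo-2-(ethenyloxy)-3-methoxyphenoxy]triisopropylsilane (ring A aryl vinyl ether) | C=COc1c(OC)cc(Br)cc1O[Si](C(C)C)(C(C)C)C(C)C | intermediate
10 | triplet 1,4-biradical, ArB–CH(•)–O–CH2–CH(•)–OAr′ (not isolated) | COc1cc([CH]OC[CH]Oc2c(OC)cc(Br)cc2O[Si](C(C)C)(C(C)C)C(C)C)cc(OC(C)=O)c1OC(C)=O | intermediate
11 | (2R,3R)-2-(3,4-diacetoxy-5-methoxyphenyl)-3-[4-bromo-2-methoxy-6-(triisopropylsilyloxy)phenoxy]oxetane (cis) | COc1cc([C@H]2OC[C@H]2Oc3c(OC)cc(Br)cc3O[Si](C(C)C)(C(C)C)C(C)C)cc(OC(C)=O)c1OC(C)=O | intermediate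
12 | (2R,3R)-2-(3,4-diacetoxy-5-methoxyphenyl)-3-(4-bromo-2-hydroxy-6-methoxyphenoxy)oxetane (cis) | COc1cc([C@H]2OC[C@H]2Oc3c(OC)cc(Br)cc3O)cc(OC(C)=O)c1OC(C)=O | intermediate
13 | 5-[(2S,3R)-7-bromo-3-(hydroxymethyl)-5-methoxy-2,3-dihydro-1,4-benzodioxin-2-yl]-3-methoxy-1,2-phenylene diacetate (cis) | COc1cc([C@@H]2Oc3cc(Br)cc(OC)c3O[C@@H]2CO)cc(OC(C)=O)c1OC(C)=O | intermediate
14 | (E)-3-(4,4,5,5-tetramethyl-1,3,2-dioxaborolan-2-yl)prop-2-en-1-ol | OC/C=C/B1OC(C)(C)C(C)(C)O1 | starting material
15 | 5-[(2S,3R)-3-(hydroxymethyl)-7-[(E)-3-hydroxyprop-1-enyl]-5-methoxy-2,3-dihydro-1,4-benzodioxin-2-yl]-3-methoxy-1,2-phenylene diacetate | COc1cc([C@@H]2Oc3cc(/C=C/CO)cc(OC)c3O[C@@H]2CO)cc(OC(C)=O)c1OC(C)=O | intermediate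
16 | 5-[(2S,3R)-3-(hydroxymethyl)-7-[(E)-3-hydroxyprop-1-enyl]-5-methoxy-2,3-dihydro-1,4-benzodioxin-2-yl]-3-methoxybenzene-1,2-diol (cis) | COc1cc([C@@H]2Oc3cc(/C=C/CO)cc(OC)c3O[C@@H]2CO)cc(O)c1O | target

Total step count: 10. Longest linear sequence: 9 steps (3 to 16, steps 2 to 10).

Steps most likely to fail

1. Step 6 (the proposed new method). Face discrimination at the biradical stage may be poor, because the hydrogen bond to the excited carbonyl is weak and the diol can also sit on the acetate carbonyls, so the oxetane may form with low enantiomeric purity. Incomplete regiocontrol (2-aryloxy isomer) and cis/trans control may add to this. The fallback uses known chemistry and sets out from 2 and 9. Irradiation at 350 nm in acetonitrile at room temperature without any chiral additive, the established triplet Paternò–Büchi reaction of aromatic aldehydes with enol ethers, should give the racemic cis-oxetane F1 after chromatographic removal of isomers. F1 is resolved by preparative HPLC on a polysaccharide chiral stationary phase, and the (2R,3R) enantiomer comes back to the route at 11.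

2. Step 8. The phenol may attack the unsubstituted oxetane carbon C4, the mode known for 3-aryloxyoxetanes, instead of benzylic C2, which the two acetoxy groups deactivate; an isomeric dioxane with a benzylic carbinol would result. The fallback sets out from 11, uses that same preference with an external nucleophile and closes the dioxane by Mitsunobu etherification instead of oxetane opening. Acetic acid with (PhO)2P(O)OH in toluene should open 11 at C4 and leave the benzylic C2–O bond untouched, giving the hydroxy acetate F2. Buffered Bu4NF frees the phenol F3. PPh3 and diisopropyl azodicarboxylate (THF, 0 °C) then join O1 to C2 with inversion, a 6-exo closure on the activated benzylic carbinol, giving the cis-dioxane acetate F4 with the configuration of 13. Coupling with 14 as in step 9 gives the triacetate F5, and methanolysis as in step 10 removes all three acetyl groups, so the fallback comes back at 16.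

3. Step 5. tert-Butoxide may attack silicon, and the phenoxide set free would close onto the chloroethyl chain to a 2,3-dihydro-1,4-benzodioxine; the elimination may also stall. The fallback sets out from 8 and replaces base-induced elimination by selenoxide syn-elimination. PhSeNa (from PhSeSePh and NaBH4, EtOH/THF, 60 °C) displaces chloride to give the selenide F6. H2O2 (THF, 0 °C) oxidises it to the selenoxide F7, which is not isolated and loses PhSeOH on warming with iPr2NH. The fallback comes back at 9.

Further compounds
F1 | step 6 | racemic cis-oxetane, equimolar mixture of 11 and its (2S,3S) enantiomer | COc1cc([C@H]2OC[C@H]2Oc3c(OC)cc(Br)cc3O[Si](C(C)C)(C(C)C)C(C)C)cc(OC(C)=O)c1OC(C)=O.COc1cc([C@@H]2OC[C@@H]2Oc3c(OC)cc(Br)cc3O[Si](C(C)C)(C(C)C)C(C)C)cc(OC(C)=O)c1OC(C)=O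
F2 | step 8 | (2R,3R)-3-(3,4-diacetoxy-5-methoxyphenyl)-2-[4-bromo-2-methoxy-6-(triisopropylsilyloxy)phenoxy]-3-hydroxypropyl acetate | COc1cc([C@@H](O)[C@@H](COC(C)=O)Oc2c(OC)cc(Br)cc2O[Si](C(C)C)(C(C)C)C(C)C)cc(OC(C)=O)c1OC(C)=O
F3 | step 8 | (2R,3R)-3-(3,4-diacetoxy-5-methoxyphenyl)-2-(4-bromo-2-hydroxy-6-methoxyphenoxy)-3-hydroxypropyl acetate | COc1cc([C@@H](O)[C@@H](COC(C)=O)Oc2c(OC)cc(Br)cc2O)cc(OC(C)=O)c1OC(C)=O
F4 | step 8 | O-acetate of 13 (cis-dioxane with CH2OAc on C3, 2S,3R in the locants of 13) | COc1cc([C@@H]2Oc3cc(Br)cc(OC)c3O[C@@H]2COC(C)=O)cc(OC(C)=O)c1OC(C)=O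
F5 | step 8 | O-acetate of 15 (triacetate of the target) | COc1cc([C@@H]2Oc3cc(/C=C/CO)cc(OC)c3O[C@@H]2COC(C)=O)cc(OC(C)=O)c1OC(C)=O
F6 | step 5 | [5-bromo-3-methoxy-2-[2-(phenylselanyl)ethoxy]phenoxy]triisopropylsilane | COc1cc(Br)cc(O[Si](C(C)C)(C(C)C)C(C)C)c1OCC[Se]c2ccccc2
F7 | step 5 | selenoxide of F6 (not isolated) | COc1cc(Br)cc(O[Si](C(C)C)(C(C)C)C(C)C)c1OCC[Se](=O)c2ccccc2
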